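The target is (R)-carvone oxidised at three further sites and carrying a prenyl chain. The cyclohexane ring C1–C6 and the side chain C8(=C9H2)–C10 are bought intact. Everything rests on disconnecting C10–C11. In one operation, a chiral phosphoric acid catalysed allylboration with an α,α-dimethylallyl boronate forms that bond, sets the C10 (S) carbinol and, through allylic transposition, delivers the prenyl group linear. The step exploits the exo-methylene carbinol C9=C8–C10(O) on ring carbon C5: in the precursor, trans-6-acetoxycarvone oxidised at C10, it is a 2-substituted acrolein. Angeloylation and a hydroxyl-relayed cis epoxidation of the ring alkene C2=C3 finish the synthesis.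

Key step: step 5

Numbering: carvone numbering is kept throughout. C1 is the carbonyl carbon, C2 the methyl-bearing ring carbon, C5 the branch carbon and C6 the acetoxy carbon. C8 is the sp2 branch carbon, C9 its exo-methylene, C10 the oxygenated branch carbon, and C11–C13 are the prenyl carbons.

Assumption: the sense of induction of the phosphoric acid is carried over from aryl and alkenyl aldehydes, where the (R)-acid gives Re-face allylation. The (S)-acid is therefore used for the Si-face addition needed here.

Step 1
Reactants: 1 (R)-(−)-carvone
Product: 2 trans-6-acetoxycarvone (5S,6S; acetoxy anti to the isopropenyl group)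
Conditions: Mn(OAc)3·2H2O (3 equiv), PhH, reflux, Dean–Stark
Reagents that add atoms: manganese triacetate dihydrate, CC(=O)[O-].CC(=O)[O-].CC(=O)[O-].[Mn+3].O.O
Why: α′-Acetoxylation of an enone by Mn(OAc)3: the trivalent manganese enolate formed on the saturated C6 side is oxidised to the α-keto radical and takes up acetate, which should enter anti to the C5 isopropenyl group to give the diequatorial trans isomer (also the thermodynamically favoured one), any cis epimer being removed by chromatography.

Step 2
Reactants: 2 trans-6-acetoxycarvone
Product: 3 10-chloro-trans-6-acetoxycarvone (side chain C(=CH2)CH2Cl)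
Conditions: Ca(OCl)2, solid CO2, CH2Cl2–H2O, 0 °C
Reagents that add atoms: calcium hypochlorite Ca(OCl)2, [Ca+2].[O-]Cl.[O-]Cl
Why: Ene-type allylic chlorination by HOCl made in the flask: the electron-rich 1,1-disubstituted alkene takes chlorine at its CH2 terminus and loses a methyl proton, so the former vinyl CH2 becomes C10H2Cl and the former methyl becomes the exo-methylene C9, while the electron-poor enone alkene, the acetate and both stereocentres are untouched.

Step 3
Reactants: 3 10-chloro-trans-6-acetoxycarvone
Product: 5 trans-6-acetoxycarvon-10-al (side chain C(=CH2)CHO), via alkoxyammonium chloride 4 (not isolated)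
Conditions: N-methylmorpholine N-oxide (anhydrous, 4 equiv), 4 Å MS, MeCN, rt; product used promptly
Reagents that add atoms: N-methylmorpholine N-oxide, C[N+]1([O-])CCOCC1
Why: Ganem-type N-oxide oxidation of an activated halide: the N-oxide oxygen displaces the allylic chloride (direct and allylic attack give the same product in this symmetrical allyl system) and the alkoxyammonium salt fragments with loss of N-methylmorpholine to the aldehyde, under conditions too mild to disturb the α-acetoxy enone or the C5 and C6 centres.

Step 4
Reactants: 6 prenyl chloride
Product: 8 2-(2-methylbut-3-en-2-yl)-4,4,5,5-tetramethyl-1,3,2-dioxaborolane (α,α-dimethylallyl pinacolboronate), via prenylmagnesium chloride 7 (not isolated)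
Conditions: Mg turnings (excess), THF, 0 °C, slow addition; then i-PrOBpin, −78 °C to rt; aq NH4Cl; distillation
Reagents that add atoms: 2-isopropoxy-4,4,5,5-tetramethyl-1,3,2-dioxaborolane, CC(C)OB1OC(C)(C)C(C)(C)O1
Why: Grignard formation followed by borylation: allylic Grignard reagents are trapped by boron electrophiles through a cyclic SE2′ transition state at the substituted γ carbon, which gives the tertiary boronate, and pinacol esters do not undergo 1,3-boron shift at ambient temperature in the absence of Lewis acids, so the branched isomer should survive work-up and distillation.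

Step 5
Reactants: 5 trans-6-acetoxycarvon-10-al; 8 α,α-dimethylallyl pinacolboronate
Product: 10 (10S)-10-hydroxy-10-prenyl-trans-6-acetoxycarvone, via pinacol borate ester 9 (not isolated)
Conditions: (S)-TRIP [(S)-3,3′-bis(2,4,6-triisopropylphenyl)-1,1′-binaphthyl-2,2′-diyl hydrogen phosphate] (5 mol %), 8 (1.5 equiv), 4 Å MS, PhMe, −30 °C; then pH 7 buffer, rt
Reagents that add atoms: none
Why: The phosphoric acid hydrogen-bonds to a boronate oxygen and to the formyl hydrogen, and addition runs through a closed six-membered chair in which boron binds the aldehyde oxygen while the unsubstituted CH2 terminus of the allyl unit bonds to C10 and the alkene migrates to the gem-dimethyl end, so the C10–C11 bond and a linear prenyl group free of any E/Z question form together. The closest known reactions are the chiral phosphoric acid catalysed allylboration of aryl, alkyl and alkenyl aldehydes with pinacol allylboronates and the uncatalysed transposing addition of α,α-dialkylallylboronates that gives linear prenyl carbinols. No ring is closed. The single new stereocentre, C10 (S), is set by the catalyst, the (S)-acid being chosen for Si-face delivery, while C5, separated from the carbonyl by the sp2 carbon C8, should bias the two faces only weakly. The step needs enantioface selectivity, secured by the catalyst at a temperature low enough to silence the uncatalysed background; linear regioselectivity, secured by the cyclic transposing transition state; and chemoselectivity, secured because the formyl group is the only unhindered carbonyl and neither the enone ketone nor the acetate reacts with allylboronates at −30 °C. The feature exploited is the exo-methylene unit C9=C8 next to C10, which makes the formyl carbon sp2-flanked and non-enolisable, so that the catalyst should treat it like the conjugated aldehydes for which it is established.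

Step 6
Reactants: 10 (10S)-10-hydroxy-10-prenyl-trans-6-acetoxycarvone; 11 angelic acid
Product: 13 (10S)-10-angeloyloxy-10-prenyl-trans-6-acetoxycarvone, via angeloyl trichlorobenzoyl anhydride 12 (not isolated)
Conditions: 11, 2,4,6-Cl3C6H2COCl, Et3N, PhMe, rt; then 10, PhMe, 75 °C (no DMAP)
Reagents that add atoms: none
Why: Yamaguchi-type esterification in its amine-only variant: the alcohol attacks the less hindered angeloyl carbonyl of the mixed anhydride, no nucleophilic catalyst is present to add to the β-carbon and turn the Z acid into the tiglate, and O-acylation leaves the C10 configuration as set.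

Step 7
Reactants: 13 (10S)-10-angeloyloxy-10-prenyl-trans-6-acetoxycarvone
Product: 14 C1 allylic alcohol of the cis-carveol type (1S; hydroxyl cis to the C5 branch and trans to the C6 acetoxy group)
Conditions: NaBH4, CeCl3·7H2O, MeOH, −78 °C; AcOH quench at −78 °C
Reagents that add atoms: none
Why: Luche 1,2-reduction: with the C5 branch and the C6 acetoxy group both equatorial on the half-chair, the cerium-activated carbonyl takes hydride axially, which places the new C1 hydroxyl equatorial, cis to the C5 branch and trans to the acetoxy group, while the two esters and the isolated alkenes are inert at −78 °C and the cold acidic quench guards against acetyl migration.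

Step 8
Reactants: 14 C1 allylic alcohol
Product: 15 cis-epoxy alcohol (2,3-epoxide syn to the C1 hydroxyl and cis to the C5 branch; 1R,2R,3S,5S,6S,10S)
Conditions: VO(acac)2 (5 mol %), t-BuOOH (1.2 equiv, in decane), CH2Cl2, 0 °C to rt
Reagents that add atoms: tert-butyl hydroperoxide, CC(C)(C)OO
Why: Hydroxyl-directed epoxidation catalysed by VO(acac)2: the C1 alkoxide and the tert-butylperoxide bind the same pentavalent vanadium centre, so oxygen is delivered to the C2=C3 face syn to the hydroxyl, which sets C2 and C3 cis to the C5 branch, and the three alkenes without an adjacent free hydroxyl react far more slowly.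

Step 9
Reactants: 15 cis-epoxy alcohol
Product: 16 target CNP0150645.2 (2S,3S,5S,6S,10S)
Conditions: Dess–Martin periodinane, NaHCO3, CH2Cl2, 0 °C to rt
Reagents that add atoms: none
Why: Dess–Martin oxidation of the secondary carbinol under bicarbonate buffering regenerates the C1 ketone and removes the relay stereocentre without touching the epoxide, the esters or the C6 centre, which already sits in its thermodynamically preferred trans arrangement.

Compound list
1 | (R)-(−)-carvone | C=C(C)[C@@H]1CC=C(C)C(=O)C1 | starting material
2 | trans-6-acetoxycarvone (5S,6S) | C=C(C)[C@@H]1CC=C(C)C(=O)[C@H]1OC(C)=O | intermediate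
3 | 10-chloro-trans-6-acetoxycarvone | C=C(CCl)[C@@H]1CC=C(C)C(=O)[C@H]1OC(C)=O | intermediate
4 | N-(allyloxy)-N-methylmorpholinium chloride derived from 3 | C=C(CO[N+]1(C)CCOCC1)[C@@H]1CC=C(C)C(=O)[C@H]1OC(C)=O.[Cl-] | intermediate (not isolated)
5 | trans-6-acetoxycarvon-10-al (2-substituted acrolein) | C=C(C=O)[C@@H]1CC=C(C)C(=O)[C@H]1OC(C)=O | intermediate
6 | prenyl chloride (1-chloro-3-methylbut-2-ene) | CC(C)=CCCl | starting material
7 | prenylmagnesium chloride | CC(C)=CC[Mg]Cl | intermediate (not isolated)
8 | 2-(2-methylbut-3-en-2-yl)-4,4,5,5-tetramethyl-1,3,2-dioxaborolane | C=CC(C)(C)B1OC(C)(C)C(C)(C)O1 | intermediate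
9 | pinacol borate ester of alcohol 10 (C10–O–Bpin) | C=C([C@H](CC=C(C)C)OB1OC(C)(C)C(C)(C)O1)[C@@H]1CC=C(C)C(=O)[C@H]1OC(C)=O | intermediate (not isolated)
10 | (10S)-10-hydroxy-10-prenyl-trans-6-acetoxycarvone | C=C([C@H](CC=C(C)C)O)[C@@H]1CC=C(C)C(=O)[C@H]1OC(C)=O | intermediate
11 | angelic acid ((Z)-2-methylbut-2-enoic acid) | C/C=C(/C)C(O)=O | starting material
12 | angelic 2,4,6-trichlorobenzoic mixed anhydride | C/C=C(/C)C(=O)OC(=O)c1c(Cl)cc(Cl)cc1Cl | intermediate (not isolated)
13 | (10S)-10-angeloyloxy-10-prenyl-trans-6-acetoxycarvone | C=C([C@H](CC=C(C)C)OC(=O)/C(C)=C\C)[C@@H]1CC=C(C)C(=O)[C@H]1OC(C)=O | intermediate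
14 | (1S)-allylic alcohol, hydroxyl cis to the C5 branch | C=C([C@H](CC=C(C)C)OC(=O)/C(C)=C\C)[C@@H]1CC=C(C)[C@H](O)[C@H]1OC(C)=O | intermediate
15 | cis-epoxy alcohol, epoxide syn to the C1 hydroxyl | C=C([C@H](CC=C(C)C)OC(=O)/C(C)=C\C)[C@@H]1C[C@@H]2O[C@]2(C)[C@H](O)[C@H]1OC(C)=O | intermediate
16 | CNP0150645.2 | C=C([C@H](CC=C(C)C)OC(=O)/C(C)=C\C)[C@@H]1C[C@@H]2O[C@]2(C)C(=O)[C@H]1OC(C)=O | target

Total step count: 9. Longest linear sequence: 8 steps from (R)-carvone (steps 1, 2, 3, 5, 6, 7, 8 and 9); step 4 is a one-step side branch.

Steps most likely to fail

Step 5. The catalysed pathway may be too slow for the hindered tertiary boronate, so that uncatalysed addition competes and the face selectivity at C10 erodes. The fallback separates bond formation from the building of the prenyl terminus. Setting out from 5, the same (S)-acid is used with commercial allyl pinacolboronate, the best-established partner for this catalysis, under the conditions of step 5. This should give, through its pinacol borate F1, the (10S)-allyl carbinol F2. Cross-metathesis of the monosubstituted alkene of F2 with 2-methyl-2-butene (second-generation Grubbs catalyst, CH2Cl2, 40 °C) then installs the gem-dimethyl terminus and comes back to the route at 10. The 1,1-disubstituted C8=C9 alkene and the trisubstituted ring alkene are too hindered to take part.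

Step 3. Displacement of the allylic chloride by the N-oxide may be sluggish, and the amine set free may isomerise or oligomerise the sensitive 2-substituted acrolein as it forms. The fallback reaches the aldehyde through the alcohol oxidation level. Setting out from 3, HCO2Na in DMF at rt should give the allylic formate F3. Brief treatment with KHCO3 in MeOH at 0 °C cleaves the primary formate far faster than the secondary acetate and gives 10-hydroxy-trans-6-acetoxycarvone F4. MnO2 in CH2Cl2 then oxidises the allylic alcohol selectively and comes back to the route at 5.

Step 6. Acyl activation may isomerise the angeloyl unit to tigloyl, the hindered allylic alcohol may acylate slowly, and prolonged heating with amine may allow acetyl migration from the C6 oxygen to the C10 oxygen. The fallback uses the acid as a carboxylate nucleophile and not as an activated acyl donor. Setting out from 5 and 8, step 5 is run with the (R)-acid, giving through its pinacol borate F5 the (10R)-alcohol F6. Mitsunobu esterification of F6 with angelic acid 11 (PPh3, DIAD, PhMe, 0 °C) proceeds with inversion at C10 and comes back to the route at 13. No activated angeloyl species and no hot base are involved, so the path to the tiglate and the migration are both avoided.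

Further compounds
F1 | step 5 | pinacol borate ester of the (10S)-allyl carbinol | C=C([C@H](CC=C)OB1OC(C)(C)C(C)(C)O1)[C@@H]1CC=C(C)C(=O)[C@H]1OC(C)=O
F2 | step 5 | (10S)-10-allyl-10-hydroxy-trans-6-acetoxycarvone | C=C([C@H](CC=C)O)[C@@H]1CC=C(C)C(=O)[C@H]1OC(C)=O
F3 | step 3 | 10-formyloxy-trans-6-acetoxycarvone | C=C(COC=O)[C@@H]1CC=C(C)C(=O)[C@H]1OC(C)=O
F4 | step 3 | 10-hydroxy-trans-6-acetoxycarvone | C=C(CO)[C@@H]1CC=C(C)C(=O)[C@H]1OC(C)=O
F5 | step 6 | pinacol borate ester of the (10R)-alcohol | C=C([C@@H](CC=C(C)C)OB1OC(C)(C)C(C)(C)O1)[C@@H]1CC=C(C)C(=O)[C@H]1OC(C)=O
F6 | step 6 | (10R)-10-hydroxy-10-prenyl-trans-6-acetoxycarvone | C=C([C@@H](CC=C(C)C)O)[C@@H]1CC=C(C)C(=O)[C@H]1OC(C)=O
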